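**Retrosynthetic overview**

- Feature: C7a, the carbon shared by rings A and B and bonded to O1, C3a and C7, is at the carboxyl oxidation level. It is therefore taken from the carbonyl carbon of a trans β-methyl-γ-aryl butyrolactone that already holds O1, C2, C3 and C3a.
- Ring B (last): the O1–C7a bond is re-formed by acid-catalysed cyclodehydration of a 3-hydroxycyclohexadienone that carries the C2 carbinol.
- Ring A (key): C7–C7a is made by an intramolecular Claisen acyl transfer. The acetyl methyl group of a (Z)-α-alkylidene lactone attacks the lactone carbonyl and the lactone oxygen leaves as the C2 alkoxide.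
- C3a=C4 comes from a Z-selective Horner–Wadsworth–Emmons coupling of an α-(diphenoxyphosphoryl) lactone (from 3,4,5-trimethoxybenzaldehyde by anti-crotylboration) with (S)-2-acetyl-2-methoxypent-4-enal (from tert-butyl acetoacetate; C5 set by asymmetric phase-transfer allylation).
- Ring order: temporary lactone ring, then ring A, then ring B.

Key step: step 11

Assumption: the sense of induction in steps 1 and 7 is taken from the behaviour of closely related substrates; both catalysts exist in either antipode, and the antipode that delivers the stated configuration is the one meant.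
Remark: enolates and phosphonate anions formed by simple deprotonation are treated as forms of the numbered compound they come from.

**Route**

Step 1
Reactants: 1 3,4,5-trimethoxybenzaldehyde; 2 (E)-crotylboronic acid pinacol ester
Product: 4 (1S,2S)-2-methyl-1-(3,4,5-trimethoxyphenyl)but-3-en-1-ol, via homoallyl pinacol borate 3 (not isolated)
Conditions: (S)-3,3'-bis(2,4,6-triisopropylphenyl)-1,1'-binaphthyl-2,2'-diyl hydrogen phosphate (5 mol%), 4 Å MS, toluene, −30 °C; aqueous NaHCO3 work-up
Reagents that add atoms: none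
Why: Chiral-phosphoric-acid-catalysed crotylboration through a closed chair transition state, in which the (E)-crotyl geometry gives the anti relationship and the (S)-acid should direct attack to the si face of the aldehyde, setting the future C2 (1S) and C3 (2S).

Step 2
Reactants: 4 (1S,2S)-2-methyl-1-(3,4,5-trimethoxyphenyl)but-3-en-1-ol
Product: 6 (1S,2S)-2-methyl-1-(3,4,5-trimethoxyphenyl)butane-1,4-diol, via bis(9-BBN) adduct 5 (not isolated)
Conditions: 9-BBN (9-borabicyclo[3.3.1]nonane, 2.2 equiv), THF, 0 °C to rt; then NaOH, H2O2, 0 °C to rt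
Reagents that add atoms: hydrogen peroxide, OO
Why: Hydroboration–oxidation with the bulky borane places boron on the terminal carbon only, and oxidation with retention gives the primary alcohol without touching either stereocentre.

Step 3
Reactants: 6 (1S,2S)-2-methyl-1-(3,4,5-trimethoxyphenyl)butane-1,4-diol
Product: 9 (4S,5S)-4-methyl-5-(3,4,5-trimethoxyphenyl)oxolan-2-one, via hydroxy aldehyde 7 (not isolated), via lactol 8 (not isolated)
Conditions: TEMPO (20 mol%), PhI(OAc)2 (2.5 equiv), CH2Cl2, rt
Reagents that add atoms: none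
Why: Oxidative lactonisation of a 1,4-diol: the oxoammonium oxidant takes the primary alcohol first, the aldehyde is trapped by the benzylic hydroxyl as the five-membered lactol, and this is oxidised again, so the trans arrangement is carried over unchanged.

Step 4
Reactants: 9 (4S,5S)-4-methyl-5-(3,4,5-trimethoxyphenyl)oxolan-2-one
Product: 11 diphenyl [(4R,5S)-4-methyl-2-oxo-5-(3,4,5-trimethoxyphenyl)oxolan-3-yl]phosphonate (C3 epimers), via lactone phosphonite 10 (not isolated)
Conditions: LiN(SiMe3)2 (1.1 equiv), THF, −78 °C; (PhO)2PCl, −78 °C to rt; then t-BuOOH, 0 °C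
Reagents that add atoms: diphenyl phosphorochloridite, ClP(Oc1ccccc1)Oc1ccccc1; tert-butyl hydroperoxide, CC(C)(C)OO
Why: C-phosphinylation of a lactone enolate with a chlorophosphite followed by oxidation of trivalent to pentavalent phosphorus gives the Ando-type phosphonate without the strong-base O-to-C phosphoryl migration that aryl phosphates would not survive; the new centre at C3 is uncontrolled and disappears in step 10 (the descriptor at C4 changes to R only because phosphorus raises the priority of C3).

Step 5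
Reactants: 12 tert-butyl acetoacetate
Product: 13 tert-butyl 2-diazo-3-oxobutanoate
Conditions: 4-acetamidobenzenesulfonyl azide, Et3N, MeCN, 0 °C to rt
Reagents that add atoms: 4-acetamidobenzenesulfonyl azide, CC(=O)Nc1ccc(cc1)S(=O)(=O)N=[N+]=[N-]
Why: Regitz diazo transfer to the doubly activated methylene group is a standard, clean reaction.

Step 6
Reactants: 13 tert-butyl 2-diazo-3-oxobutanoate
Product: 14 tert-butyl 2-methoxy-3-oxobutanoate (racemic)
Conditions: Rh2(OAc)4 (1 mol%), MeOH (5 equiv), CH2Cl2, 40 °C
Reagents that add atoms: methanol, CO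
Why: O–H insertion of the rhodium carbenoid into methanol installs the α-methoxy group at the correct carbon in one operation; the centre is still epimerisable and is fixed only in step 7.

Step 7
Reactants: 14 tert-butyl 2-methoxy-3-oxobutanoate; 15 allyl bromide
Product: 16 tert-butyl (2R)-2-acetyl-2-methoxypent-4-enoate
Conditions: (S)-4,4-dibutyl-2,6-bis(3,4,5-trifluorophenyl)-4,5-dihydro-3H-dinaphtho[2,1-c:1',2'-e]azepinium bromide (2 mol%), CsOH·H2O, toluene, −40 °C
Reagents that add atoms: none
Why: Asymmetric phase-transfer alkylation of an α-oxygenated β-keto ester: the chiral ammonium cation carries the enolate as a tight ion pair and shields one face, so allyl bromide C-alkylates the other and sets the quaternary centre (future C5; R here, S after the priority change on reduction), with the tert-butyl ester helping facial discrimination and resisting hydrolysis.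

Step 8
Reactants: 16 tert-butyl (2R)-2-acetyl-2-methoxypent-4-enoate
Product: 17 (2S)-2-methoxy-2-(prop-2-en-1-yl)butane-1,3-diol (C3 epimers)
Conditions: LiAlH4 (2 equiv), THF, 0 °C to rt
Reagents that add atoms: none
Why: Hydride reduction of ketone and ester with LiAlH4 brings both carbons to the alcohol level without touching the quaternary centre; the new carbinol centre is uncontrolled and is removed in step 9.

Step 9
Reactants: 17 (2S)-2-methoxy-2-(prop-2-en-1-yl)butane-1,3-diol
Product: 18 (2S)-2-acetyl-2-methoxypent-4-enal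
Conditions: Dess–Martin periodinane (2.6 equiv), CH2Cl2, 0 °C to rt; used promptly
Reagents that add atoms: none
Why: Dess–Martin oxidation of the primary and the secondary alcohol under non-basic conditions gives the keto aldehyde without retro-Claisen cleavage, and C5 cannot epimerise because it bears no hydrogen.

Step 10
Reactants: 11 diphenyl [(4R,5S)-4-methyl-2-oxo-5-(3,4,5-trimethoxyphenyl)oxolan-3-yl]phosphonate; 18 (2S)-2-acetyl-2-methoxypent-4-enal
Product: 19 (3Z,4S,5S)-3-[(2S)-2-acetyl-2-methoxypent-4-en-1-ylidene]-4-methyl-5-(3,4,5-trimethoxyphenyl)oxolan-2-one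
Conditions: 11 (1.15 equiv), NaH (1.1 equiv), THF, 0 °C; then 18, −78 to 0 °C
Reagents that add atoms: none
Why: Horner–Wadsworth–Emmons olefination in the Ando variant, in which the diaryl phosphonate makes elimination fast relative to reversal of the addition so that the kinetic adduct gives the (Z)-alkylidene lactone with the side chain beside the lactone carbonyl; the aldehyde should react in preference to the hindered methyl ketone, and any C5 epimer left from step 7 becomes a separable diastereomer here.

Step 11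
Reactants: 19 (3Z,4S,5S)-3-[(2S)-2-acetyl-2-methoxypent-4-en-1-ylidene]-4-methyl-5-(3,4,5-trimethoxyphenyl)oxolan-2-one
Product: 21 (6S)-3-hydroxy-4-[(1S,2S)-1-hydroxy-1-(3,4,5-trimethoxyphenyl)propan-2-yl]-6-methoxy-6-(prop-2-en-1-yl)cyclohexa-2,4-dien-1-one, via bicyclic lithium hemiketal alkoxide 20 (not isolated)
Conditions: LiN(SiMe3)2 (2.2 equiv), THF (dilute), −78 to 0 °C; then 1 M HCl to pH 4, 0 °C
Reagents that add atoms: none
Why: The base removes a proton from the acetyl methyl group, the only enolisable position (C5 is quaternary and C3–H is cross-conjugated with the lactone carbonyl), and the enolate carbon C7 adds to the lactone carbonyl C7a to give the tetrahedral alkoxide 20, which collapses with loss of the C2 alkoxide; deprotonation of the new cyclic 1,3-dicarbonyl by the second equivalent of base then makes the transfer irreversible. The closest known reaction type is the intramolecular Claisen (Dieckmann-type) acylation of a ketone enolate by a lactone, which gives a cyclic 1,3-diketone and a free alcohol. Ring A closes in a 6-(enolendo)-exo-trig mode at the lactone carbonyl, with the cis C3a=C4 bond inside the new ring. No stereocentre is formed; C2, C3 and C5 are spectators and C7a returns to trigonal on collapse. The step needs the Z geometry fixed in step 10 and C- over O-acylation; the latter should be secured by reversibility, because an enol lactone from O-attack can be reopened by the tethered alkoxide whereas the diketonate is a sink.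

Step 12
Reactants: 21 (6S)-3-hydroxy-4-[(1S,2S)-1-hydroxy-1-(3,4,5-trimethoxyphenyl)propan-2-yl]-6-methoxy-6-(prop-2-en-1-yl)cyclohexa-2,4-dien-1-one
Product: 22 (2S,3S,5S)-5-methoxy-3-methyl-5-(prop-2-en-1-yl)-2-(3,4,5-trimethoxyphenyl)-2,3-dihydro-1-benzofuran-6(5H)-one
Conditions: pyridinium p-toluenesulfonate (10 mol%), 4 Å MS, CH2Cl2, rt
Reagents that add atoms: none
Why: Acid-catalysed cyclodehydration to a vinylogous ester, in which the C2 hydroxyl can reach only C7a and closes ring B (5-exo-trig) through a hemiketal that loses water; the C2–O bond stays intact, so the trans C2/C3 arrangement and C5 are unchanged, and mild acid at room temperature should avoid allyl migration from C5.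

**Compound list**

1 | 3,4,5-trimethoxybenzaldehyde | COc1cc(C=O)cc(OC)c1OC | starting material
2 | (E)-crotylboronic acid pinacol ester | C/C=C/CB1OC(C)(C)C(C)(C)O1 | starting material
3 | 4,4,5,5-tetramethyl-2-{[(1S,2S)-2-methyl-1-(3,4,5-trimethoxyphenyl)but-3-en-1-yl]oxy}-1,3,2-dioxaborolane | C=C[C@H](C)[C@H](OB1OC(C)(C)C(C)(C)O1)c1cc(OC)c(OC)c(OC)c1 | intermediate
4 | (1S,2S)-2-methyl-1-(3,4,5-trimethoxyphenyl)but-3-en-1-ol | C=C[C@H](C)[C@H](O)c1cc(OC)c(OC)c(OC)c1 | intermediate
5 | 9-[(3S,4S)-4-(9-borabicyclo[3.3.1]nonan-9-yloxy)-3-methyl-4-(3,4,5-trimethoxyphenyl)butyl]-9-borabicyclo[3.3.1]nonane | C1CCC2CCCC1B2CC[C@H](C)[C@H](OB1C2CCCC1CCC2)c1cc(OC)c(OC)c(OC)c1 | intermediate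
6 | (1S,2S)-2-methyl-1-(3,4,5-trimethoxyphenyl)butane-1,4-diol | OCC[C@H](C)[C@H](O)c1cc(OC)c(OC)c(OC)c1 | intermediate
7 | (3S,4S)-4-hydroxy-3-methyl-4-(3,4,5-trimethoxyphenyl)butanal | O=CC[C@H](C)[C@H](O)c1cc(OC)c(OC)c(OC)c1 | intermediate
8 | (4S,5S)-4-methyl-5-(3,4,5-trimethoxyphenyl)oxolan-2-ol (anomers) | OC1C[C@H](C)[C@@H](c2cc(OC)c(OC)c(OC)c2)O1 | intermediate
9 | (4S,5S)-4-methyl-5-(3,4,5-trimethoxyphenyl)oxolan-2-one | O=C1C[C@H](C)[C@@H](c2cc(OC)c(OC)c(OC)c2)O1 | intermediate
10 | diphenyl [(4R,5S)-4-methyl-2-oxo-5-(3,4,5-trimethoxyphenyl)oxolan-3-yl]phosphonite (C3 epimers) | O=C1C(P(Oc2ccccc2)Oc2ccccc2)[C@H](C)[C@@H](c2cc(OC)c(OC)c(OC)c2)O1 | intermediate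
11 | diphenyl [(4R,5S)-4-methyl-2-oxo-5-(3,4,5-trimethoxyphenyl)oxolan-3-yl]phosphonate (C3 epimers) | O=C1C(P(=O)(Oc2ccccc2)Oc2ccccc2)[C@H](C)[C@@H](c2cc(OC)c(OC)c(OC)c2)O1 | intermediate
12 | tert-butyl acetoacetate | CC(=O)CC(=O)OC(C)(C)C | starting material
13 | tert-butyl 2-diazo-3-oxobutanoate | CC(=O)C(=[N+]=[N-])C(=O)OC(C)(C)C | intermediate
14 | tert-butyl 2-methoxy-3-oxobutanoate (racemic) | CC(=O)C(OC)C(=O)OC(C)(C)C | intermediate
15 | allyl bromide | C=CCBr | starting material
16 | tert-butyl (2R)-2-acetyl-2-methoxypent-4-enoate | CC(=O)[C@](OC)(CC=C)C(=O)OC(C)(C)C | intermediate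
17 | (2S)-2-methoxy-2-(prop-2-en-1-yl)butane-1,3-diol (C3 epimers) | CC(O)[C@](OC)(CC=C)CO | intermediate
18 | (2S)-2-acetyl-2-methoxypent-4-enal | CC(=O)[C@](OC)(CC=C)C=O | intermediate
19 | (3Z,4S,5S)-3-[(2S)-2-acetyl-2-methoxypent-4-en-1-ylidene]-4-methyl-5-(3,4,5-trimethoxyphenyl)oxolan-2-one | CC(=O)[C@](OC)(CC=C)/C=C1/[C@H](C)[C@@H](c2cc(OC)c(OC)c(OC)c2)OC1=O | intermediate
20 | lithium (2S,3S,5S)-5-methoxy-3-methyl-6-oxo-5-(prop-2-en-1-yl)-2-(3,4,5-trimethoxyphenyl)-2,3,5,6,7,7a-hexahydro-1-benzofuran-7a-olate (C7a epimers) | [Li+].C=CC[C@]1(OC)C=C2C([O-])(CC1=O)O[C@H](c1cc(OC)c(OC)c(OC)c1)[C@H]2C | intermediate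
21 | (6S)-3-hydroxy-4-[(1S,2S)-1-hydroxy-1-(3,4,5-trimethoxyphenyl)propan-2-yl]-6-methoxy-6-(prop-2-en-1-yl)cyclohexa-2,4-dien-1-one | C=CC[C@]1(OC)C=C([C@H](C)[C@H](O)c2cc(OC)c(OC)c(OC)c2)C(O)=CC1=O | intermediate
22 | (2S,3S,5S)-5-methoxy-3-methyl-5-(prop-2-en-1-yl)-2-(3,4,5-trimethoxyphenyl)-2,3-dihydro-1-benzofuran-6(5H)-one | C=CC[C@]1(OC)C=C2C(=CC1=O)O[C@H](c1cc(OC)c(OC)c(OC)c1)[C@H]2C | target

**Step count and risks**

Total step count: 12. Longest linear sequence: 8 steps (steps 5 to 12, from tert-butyl acetoacetate); the lactone branch is 7 steps (steps 1 to 4, then 10 to 12).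

Steps most likely to fail:

Step 11. The rigid, conjugated Z-alkylidene lactone may hold C7 off the approach line to C7a, and the tethered C2 alkoxide may re-close the lactone faster than the diketone is trapped as its enolate, so that intermolecular condensation takes over. The fallback changes the acyl donor from the lactone to an open-chain N-methoxy-N-methyl amide whose C2 oxygen is silylated, so that nothing can return to C7a. It sets out from lactone 9. Me(MeO)NH·HCl with AlMe3 opens 9 to the hydroxy Weinreb amide F1, and Et3SiCl with imidazole gives the triethylsilyl ether F2. LiN(SiMe3)2, then (PhO)2PCl, then t-BuOOH gives the α-(diphenoxyphosphoryl) amide F3, and NaH with keto aldehyde 18 gives the (Z)-enamide F4. LiN(SiMe3)2 then closes ring A through the stable tetrahedral chelate of the amide to the O-silylated hydroxy-dienone F5. TsOH·H2O in aqueous THF removes the silyl group and closes ring B, so the fallback comes back to the route at target 22.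

Step 10. The fully substituted phosphonate anion may add too slowly to the neopentyl-type aldehyde, so that on warming the Z preference erodes or the keto aldehyde is lost by deformylation. The fallback replaces olefination by aldol addition, dehydration and isomerisation. It sets out from lactone 9 and keto aldehyde 18. The lithium enolate of 9 (LiN(SiMe3)2, THF, −78 °C) adds to the aldehyde group of 18 to give the aldol adduct F6, and MsCl with Et3N gives the mesylate F7. DBU eliminates F7 to the alkylidene lactone as a mixture of 19 and its (E)-isomer F8. The isomers are separated, F8 is re-equilibrated by sensitised irradiation and separated again, and the route is rejoined at 19.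

Step 7. Facial discrimination in the ion pair of an acyclic α-methoxy enolate, whose geometry is not fixed, may be poor, and the sense of induction is not secured by a direct precedent. The fallback gives up catalytic control and uses the enantiopure lactone half as the resolving element. It sets out from 14. K2CO3 and allyl bromide in acetone give the racemic keto ester F9, LiAlH4 gives the racemic diol F10, and Dess–Martin periodinane gives the racemic keto aldehyde F11. Olefination with 11 as in step 10 gives 19 together with its C5 epimer F12; the two diastereomers are separated by chromatography and the route is rejoined at 19.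

**Further compounds**

F1 | step 11 | (3S,4S)-4-hydroxy-N-methoxy-N,3-dimethyl-4-(3,4,5-trimethoxyphenyl)butanamide | CON(C)C(=O)C[C@H](C)[C@H](O)c1cc(OC)c(OC)c(OC)c1
F2 | step 11 | (3S,4S)-N-methoxy-N,3-dimethyl-4-[(triethylsilyl)oxy]-4-(3,4,5-trimethoxyphenyl)butanamide | CON(C)C(=O)C[C@H](C)[C@H](O[Si](CC)(CC)CC)c1cc(OC)c(OC)c(OC)c1
F3 | step 11 | diphenyl {(3R,4S)-1-[methoxy(methyl)amino]-3-methyl-1-oxo-4-[(triethylsilyl)oxy]-4-(3,4,5-trimethoxyphenyl)butan-2-yl}phosphonate (C2 epimers) | CON(C)C(=O)C(P(=O)(Oc1ccccc1)Oc1ccccc1)[C@H](C)[C@H](O[Si](CC)(CC)CC)c1cc(OC)c(OC)c(OC)c1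
F4 | step 11 | (2Z,4S)-4-acetyl-N,4-dimethoxy-N-methyl-2-{(1S,2S)-1-[(triethylsilyl)oxy]-1-(3,4,5-trimethoxyphenyl)propan-2-yl}hepta-2,6-dienamide | CC(=O)[C@](OC)(CC=C)/C=C(/[C@H](C)[C@H](O[Si](CC)(CC)CC)c1cc(OC)c(OC)c(OC)c1)C(=O)N(C)OC
F5 | step 11 | (6S)-3-hydroxy-6-methoxy-6-(prop-2-en-1-yl)-4-{(1S,2S)-1-[(triethylsilyl)oxy]-1-(3,4,5-trimethoxyphenyl)propan-2-yl}cyclohexa-2,4-dien-1-one | C=CC[C@]1(OC)C=C([C@H](C)[C@H](O[Si](CC)(CC)CC)c2cc(OC)c(OC)c(OC)c2)C(O)=CC1=O
F6 | step 10 | (4S,5S)-3-[(2S)-2-acetyl-1-hydroxy-2-methoxypent-4-en-1-yl]-4-methyl-5-(3,4,5-trimethoxyphenyl)oxolan-2-one (diastereomers at C3 and the carbinol carbon) | CC(=O)[C@](OC)(CC=C)C(O)C1[C@H](C)[C@@H](c2cc(OC)c(OC)c(OC)c2)OC1=O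
F7 | step 10 | (2S)-2-acetyl-2-methoxy-1-[(4S,5S)-4-methyl-2-oxo-5-(3,4,5-trimethoxyphenyl)oxolan-3-yl]pent-4-en-1-yl methanesulfonate (diastereomers) | CC(=O)[C@](OC)(CC=C)C(OS(C)(=O)=O)C1[C@H](C)[C@@H](c2cc(OC)c(OC)c(OC)c2)OC1=O
F8 | step 10 | (3E,4S,5S)-3-[(2S)-2-acetyl-2-methoxypent-4-en-1-ylidene]-4-methyl-5-(3,4,5-trimethoxyphenyl)oxolan-2-one | CC(=O)[C@](OC)(CC=C)/C=C1\[C@H](C)[C@@H](c2cc(OC)c(OC)c(OC)c2)OC1=O
F9 | step 7 | tert-butyl (2RS)-2-acetyl-2-methoxypent-4-enoate | CC(=O)C(OC)(CC=C)C(=O)OC(C)(C)C
F10 | step 7 | 2-methoxy-2-(prop-2-en-1-yl)butane-1,3-diol (all stereoisomers) | CC(O)C(OC)(CC=C)CO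
F11 | step 7 | (2RS)-2-acetyl-2-methoxypent-4-enal | CC(=O)C(OC)(CC=C)C=O
F12 | step 7 | (3Z,4S,5S)-3-[(2R)-2-acetyl-2-methoxypent-4-en-1-ylidene]-4-methyl-5-(3,4,5-trimethoxyphenyl)oxolan-2-one | CC(=O)[C@@](OC)(CC=C)/C=C1/[C@H](C)[C@@H](c2cc(OC)c(OC)c(OC)c2)OC1=O
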